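## Structural features

Ring A is a pentasubstituted benzene (chromene numbering is used for it) that carries a methoxy group at C7, is fused through O1/C8a and C4a to a 2,2-dimethyl-2H-pyran, and is fused through C5 and C6 to a cyclopentane made up of a benzylic CH2 and two methine carbons. These methines, Cd (bonded to the CH2) and Ca (bonded to C5 of ring A), are shared with a cyclobutane that is completed by Cb, which bears a 3,4-dihydroxyphenyl ring, and Cc, a C(CH3)2 unit. Cd, Ca and Cb are three contiguous stereocentres (S, R and S): the five/four ring fusion is cis and the aryl groups on Ca and Cb are trans, so the hydrogen on Cb points into the concave face of the bicyclo[3.2.0]heptane. Fragile elements are the electron-rich chromene alkene with its tertiary allylic aryl ether (acid, electrophiles, hydrogenation, ultraviolet light), the free catechol (oxidation), the aryl methyl ether that must outlast any phenol deprotection, and the strained cyclobutane with benzylic C–C bonds. The real difficulty is the trans-1,2-diaryl pattern next to the quaternary Cc: any external hydrogen reagent reaches Cb from the convex face and would give the cis isomer, and ring A, with five different substituents, tolerates no regiochemical error. The key step exploits the fact that Ca and Cb are adjacent ring carbons, each bonded to one aryl group on opposite faces: this is the pattern of an anti 1,2-diarylation of a Ca=Cb cyclobutene, in which the ring A–Ca bond is made intramolecularly through the CH2 tether from Cd, the only stereocentre that must be present beforehand.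

## Logic of the disconnections

30 ⇒ 28 ⇒ 27. The two phenolic O–H bonds are exchanged for acetal C–O bonds, and one stage further back the C–H bond at Cb is exchanged for a C–B bond on the same (concave) face. The reason is that boron is what a metallate shift leaves on Cb, and protonolysis with retention is the one way to place hydrogen on the concave face. The skeleton is unchanged, but the stereochemical problem at Cb becomes a substitution with memory. The forward steps must therefore be stereoretentive, the phenol protection must be inert to fluoride, and the final deprotection must spare the chromene and the methyl ether.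

27 ⇒ 22 + 25 (made in the flask from 24). Two bonds are cut, C5(ring A)–Ca and Cb–C(aryl), and the cyclopentane is opened. Both aryl groups are then introduced across one alkene in a single operation, and the trans relationship follows from the mechanism instead of from reagent approach. The gain is large: 22 has a single stereocentre (Cd), and the catechol becomes a simple aryl anion. The forward step must be an anti addition across a trisubstituted cyclobutene, must run intramolecularly from an aryl triflate on the tether face, and must tolerate the chromene.

22 ⇒ 21 ⇒ 20. The C–B bond at Cb is traced to an enol C–O triflate bond, and both triflate S–O bonds are traced to the phenol and the ketone of 20. The ketone sits next to the quaternary Cc and can enolise only towards Ca, so the position of the alkene is unambiguous. One pair of reagents then makes both sulfonates. The demand is a borylation that distinguishes an alkenyl triflate from a hindered aryl triflate.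

20 ⇒ 19 ⇒ 17 + 8 (through 18). The C6–CH2 bond is cut, after the carbamate C–O bond is restored on the phenol. This divides the molecule into an achiral ring A half and a small chiral four-membered ketone whose stereocentre is not on the reacting carbon. The forward step is an sp3–sp2 coupling at a doubly ortho-substituted aryl iodide that must tolerate a ketone, and the carbamate must come off under conditions mild enough for the cyclobutanone.

17 ⇒ 13 ⇒ 12 ⇒ 10 ⇒ 9. The C6–I bond, the carbamate, the C3=C4 alkene and finally the pyranone ring (one C–C and one C–O bond to a three-carbon ketone) are removed in turn. The two phenols of 9 are equivalent, so the annulation can give only one chromanone and the oxygen pattern of ring A is fixed by construction. The remaining phenol then carries the directing group that singles out C6. The demand is a lithiation that is selective for the position between carbamate and methoxy and is run cold enough to leave the chromene untouched.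

8 ⇒ 7 ⇒ 6 ⇒ 5 ⇒ 1 + 2. After functional-group changes at the side-chain carbon (I, OH, OAc) and a resolution, two ring bonds of the cyclobutanone are cut (C(=O)–CH2 and CMe2–CH), which is a [2+2] disconnection to a ketene equivalent and a terminal alkene. The quaternary carbon, the ketone and the future Cd are set in one step from two bulk chemicals. The price is that Cd is formed racemic and must be resolved at the cheapest stage.

24 ⇒ 23. The two acetal C–O bonds are cut to give the bromocatechol. The demand is only that the protecting groups survive lithium–bromine exchange, palladium catalysis and fluoride.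

## Other disconnections considered

Alternative 1: The cut removes two bonds of ring A itself (C4a–C5 and C8–C8a), so the benzene ring is made last on a finished cyclobuta-fused cyclopentene. In the forward key step a malonate anion adds to the β-chlorovinyl methyl ketone A1 with loss of chloride, the methyl ketone enolate closes onto one ester carbonyl, and tautomerisation gives the resorcylate A2.
- In favour: aromatisation gives a strong driving force and every elementary step is conventional carbonyl chemistry, so on mechanistic certainty this alternative is better than the chosen plan. The substitution pattern of ring A is fixed by construction and not by a regioselective metalation, which is also a point in its favour. It equals the chosen plan in carrying the catechol as acetal ethers.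
- Against: the annulation creates no stereocentre. Cd, Ca and Cb, including the concave hydrogen on Cb, must already be present in A1, so the hard problem is only moved upstream. A2 is also far from the target: selective O-methylation, conversion of the ester into the dimethylpyran ring and deprotection would cost five or more steps, against two after the chosen key step.
- Comparison: structurally it is less convergent, because ring A and the chromene are built linearly on the valuable bicyclic core. Mechanistically it is safer at the key step itself. In step economy it is clearly longer.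

Alternative 2: The cut is the Ca–Cb bond: the cyclobutane is viewed as the pyrrolidine A3, whose nitrogen bridges Ca and Cb, minus that nitrogen. In the forward key step A3 is N-aminated by an anomeric-amide reagent, the isodiazene loses dinitrogen, and the 1,4-diradical closes to the Ca–Cb bond of the chromanone A4.
- In favour: 2,5-diarylpyrrolidines can be assembled with good stereocontrol, and the diradical is expected to collapse faster than it rotates. The trans-diaryl pattern and the concave hydrogen on Cb would then simply be inherited, which is better than the chosen plan, where a separate stereoretentive protodeboronation is needed. The reagent is metal-free.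
- Against: the diradical has an easy β-scission of the Cd–Cc bond into two conjugated alkenes, and the bond to be formed joins two benzylic carbons, one of them next to the quaternary Cc. The chromene must be carried as a chromanone, so reduction, dehydration and desilylation follow (three steps against two). A3, with three stereocentres on a fused indane, would itself need a long synthesis.
- Comparison: structurally the two plans are equal in forming one ring of the strained bicycle late. Mechanistically the alternative uses known chemistry but faces a fragmentation pathway specific to this substrate. In step economy it is poorer both before and after its key step.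

Alternative 3: The cut is the Cb–Cc bond, made by contraction of a cyclopentanone. In the forward key step the α-diazoketone A5 is irradiated in an alcohol solvent, Cb migrates with retention to the carbene carbon Cc, and the ketene is trapped as the methyl ester A6.
- In favour: the Wolff ring contraction is a classical route from five- to four-membered rings, migration with retention keeps Cb intact, and a diquinane precursor is easier to assemble than a cyclobutane. On precedent for the key step it is better than the chosen plan.
- Against: A6 carries hydrogen and an ester on Cc where the target has two methyl groups. Alkylation to the quaternary ester, reduction of a neopentyl-type ester to methyl and deprotection would add about five steps. The 2H-chromene is itself photoactive at the wavelengths used for diazoketones.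
- Comparison: structurally it reaches the same bicyclic core but with the wrong substituents on Cc. Mechanistically the two plans are equal in relying on a stereospecific 1,2-shift for Cb. In step economy and functional-group fit the alternative is weaker.

Key step: step 14

Remarks on the chemistry (assumptions, one line each):
- The catechol is carried as its bis(methoxymethyl) ether and not as silyl ethers, because the fluoride needed for protodeboronation would strip aryl silyl ethers first and leave a phenoxide on the ring attached to the carbon that must take up carbanion character.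
- Boron on Cb carries one aryl and two alkyl groups, so the hydrated tetrabutylammonium fluoride protocol for aryl(dialkyl) tertiary boronates is used, not CsF with water.
- An N-isopropyl carbamate (removable with mild base) serves as directing group; it is removed before boron is introduced, and both triflates are then installed together.
- The pinacol ester is kept on boron because direct transmetalation within the molecule is geometrically impossible, so the usual reason for a bulkier diol does not apply.

## Route

Step 1
Reactants: 1 N,N-dimethylisobutyramide; 2 allyl acetate
Product: 5 rac-(2,2-dimethyl-3-oxocyclobutyl)methyl acetate, via keteniminium triflate 3 (not isolated), via cyclobutaniminium triflate 4 (not isolated)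
Conditions: (CF3SO2)2O, 2,4,6-collidine, ClCH2CH2Cl, −20 °C → reflux; then NaHCO3 (aq), rt
Reagents that add atoms: water, O
Why: O-triflation of the amide and elimination give the keteniminium 3, which adds to the terminal alkene in a stepwise [2+2] (iminium carbon to CH2, CMe2 to CH), so hydrolysis of 4 should give the 3-substituted 2,2-dimethylcyclobutanone as a racemate; keteniminium–alkene [2+2] cycloaddition.

Step 2
Reactants: 5 rac-(2,2-dimethyl-3-oxocyclobutyl)methyl acetate
Product: 6 [(1S)-2,2-dimethyl-3-oxocyclobutyl]methyl acetate
Conditions: preparative SFC on amylose tris(3,5-dimethylphenylcarbamate), CO2/i-PrOH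
Reagents that add atoms: none
Why: Chromatographic resolution on a polysaccharide phase at the cheapest stage sets Cd; the (S) assignment is to be secured by correlation with 8 made from a terpene of known configuration (see the fallback to step 1).

Step 3
Reactants: 6 [(1S)-2,2-dimethyl-3-oxocyclobutyl]methyl acetate
Product: 7 (3S)-3-(hydroxymethyl)-2,2-dimethylcyclobutan-1-one
Conditions: K2CO3, MeOH, 0 °C → rt
Reagents that add atoms: none
Why: Base-catalysed transesterification frees the primary alcohol; the stereocentre is β to the carbonyl, so it cannot epimerise by enolisation, and a γ-hydroxy ketone has no retro-aldol path.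

Step 4
Reactants: 7 (3S)-3-(hydroxymethyl)-2,2-dimethylcyclobutan-1-one
Product: 8 (3S)-3-(iodomethyl)-2,2-dimethylcyclobutan-1-one
Conditions: I2, PPh3, imidazole, CH2Cl2, 0 °C → rt
Reagents that add atoms: iodine, II
Why: Appel iodination of the primary alcohol under essentially neutral conditions; no strong base is present that could form the enolate and displace the γ-iodide.

Step 5
Reactants: 9 2′,6′-dihydroxy-4′-methoxyacetophenone
Product: 10 5-hydroxy-7-methoxy-2,2-dimethylchroman-4-one
Conditions: acetone, pyrrolidine, EtOH, reflux
Reagents that add atoms: acetone, CC(C)=O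
Why: Kabbe condensation (enamine aldol condensation with acetone, then oxa-Michael closure); the two phenols of 9 are equivalent, so only one chromanone can form and the second phenol remains at C5.

Step 6
Reactants: 10 5-hydroxy-7-methoxy-2,2-dimethylchroman-4-one
Product: 12 7-methoxy-2,2-dimethyl-2H-chromen-5-ol, via chromane-4,5-diol 11 (not isolated)
Conditions: LiAlH4, THF, 0 °C → rt; H2O then NaOH (aq) work-up; then pyridinium p-toluenesulfonate (cat.), toluene, 60 °C
Reagents that add atoms: none
Why: Hydride reduces the hydrogen-bonded aryl ketone to the benzylic alcohol 11, which loses water through an oxygen-stabilised benzylic cation (E1) under very mild acid to give the 2H-chromene; reduction–dehydration.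

Step 7
Reactants: 12 7-methoxy-2,2-dimethyl-2H-chromen-5-ol
Product: 13 7-methoxy-2,2-dimethyl-2H-chromen-5-yl N-isopropylcarbamate
Conditions: i-PrNCO, Et3N (cat.), CH2Cl2, rt
Reagents that add atoms: isopropyl isocyanate, CC(C)N=C=O
Why: Base-catalysed addition of the phenol to the isocyanate gives an N-monoalkyl carbamate, a strong directing group that can later be removed by mild base through an E1cB pathway.

Step 8
Reactants: 13 7-methoxy-2,2-dimethyl-2H-chromen-5-yl N-isopropylcarbamate
Product: 17 6-iodo-7-methoxy-2,2-dimethyl-2H-chromen-5-yl N-isopropylcarbamate, via N-silyl carbamate 14 (not isolated), via C6 aryllithium 15 (not isolated), via N-silyl iodide 16 (not isolated)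
Conditions: Me3SiOTf, TMEDA, Et2O, rt; s-BuLi (2.2 equiv), TMEDA, −78 °C; I2, THF, −78 °C; NH4Cl/Na2S2O3 (aq)
Reagents that add atoms: iodine, II
Why: In situ N-silylation masks the N–H, the carbamate then directs lithiation to C6 (its only free ortho position, further acidified by the flanking methoxy group), iodine traps 15, and aqueous work-up removes silicon from 16; directed ortho-metalation, kept at −78 °C to avoid carbamoyl migration and attack on the chromene.

Step 9
Reactants: 8 (3S)-3-(iodomethyl)-2,2-dimethylcyclobutan-1-one; 17 6-iodo-7-methoxy-2,2-dimethyl-2H-chromen-5-yl N-isopropylcarbamate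
Product: 19 6-{[(1S)-2,2-dimethyl-3-oxocyclobutyl]methyl}-7-methoxy-2,2-dimethyl-2H-chromen-5-yl N-isopropylcarbamate, via alkylzinc iodide 18 (not isolated)
Conditions: 8, Zn dust, LiCl, THF, 25–35 °C; then 17, Pd(OAc)2 (3 mol%), 2-dicyclohexylphosphino-2′,6′-dimethoxybiphenyl (SPhos, 6 mol%), THF, 40 °C
Reagents that add atoms: none
Why: Zinc inserts into the primary C–I bond to give a ketone-tolerant alkylzinc iodide, and Negishi coupling with a bulky biarylphosphine joins it to the doubly ortho-substituted aryl iodide; Cd is not a reacting centre and keeps its configuration.

Step 10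
Reactants: 19 6-{[(1S)-2,2-dimethyl-3-oxocyclobutyl]methyl}-7-methoxy-2,2-dimethyl-2H-chromen-5-yl N-isopropylcarbamate
Product: 20 (3S)-3-[(5-hydroxy-7-methoxy-2,2-dimethyl-2H-chromen-6-yl)methyl]-2,2-dimethylcyclobutan-1-one
Conditions: NaOH (1 M aq), EtOH, 0 °C → rt
Reagents that add atoms: none
Why: Hydroxide removes the carbamate N–H proton and the aryloxide is expelled (E1cB), the isocyanate being hydrolysed; the cyclobutanone stereocentre is β to the carbonyl and cannot epimerise.

Step 11
Reactants: 20 (3S)-3-[(5-hydroxy-7-methoxy-2,2-dimethyl-2H-chromen-6-yl)methyl]-2,2-dimethylcyclobutan-1-one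
Product: 21 7-methoxy-2,2-dimethyl-6-{[(1S)-2,2-dimethyl-3-(trifluoromethanesulfonyloxy)cyclobut-3-en-1-yl]methyl}-2H-chromen-5-yl trifluoromethanesulfonate
Conditions: KN(SiMe3)2 (2.3 equiv), THF, −78 °C; PhN(SO2CF3)2 (2.5 equiv), −78 °C → rt
Reagents that add atoms: N-phenylbis(trifluoromethanesulfonimide), O=S(=O)(N(c1ccccc1)S(=O)(=O)C(F)(F)F)C(F)(F)F
Why: Two equivalents of base give the phenoxide and the only possible enolate (Cc is quaternary, so deprotonation occurs at Ca), and the triflimide sulfonylates both oxygens; O-triflation of enolate and phenoxide.

Step 12
Reactants: 21 7-methoxy-2,2-dimethyl-6-{[(1S)-2,2-dimethyl-3-(trifluoromethanesulfonyloxy)cyclobut-3-en-1-yl]methyl}-2H-chromen-5-yl trifluoromethanesulfonate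
Product: 22 6-{[(1S)-2,2-dimethyl-3-(4,4,5,5-tetramethyl-1,3,2-dioxaborolan-2-yl)cyclobut-3-en-1-yl]methyl}-7-methoxy-2,2-dimethyl-2H-chromen-5-yl trifluoromethanesulfonate
Conditions: B2pin2, PdCl2(PPh3)2 (3 mol%), PPh3 (6 mol%), KOPh, toluene, 50 °C
Reagents that add atoms: bis(pinacolato)diboron, CC1(C)OB(OC1(C)C)B1OC(C)(C)C(C)(C)O1
Why: Miyaura borylation: oxidative addition of zerovalent palladium to the alkenyl triflate is far faster than to the electron-rich, doubly ortho-substituted aryl triflate, and phenoxide-assisted transmetalation with the diboron gives the alkenyl boronate; coupling of the boronate with its own aryl triflate is geometrically impossible within the molecule.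

Step 13
Reactants: 23 4-bromobenzene-1,2-diol
Product: 24 4-bromo-1,2-bis(methoxymethoxy)benzene
Conditions: CH3OCH2Cl, i-Pr2NEt, CH2Cl2, 0 °C → rt
Reagents that add atoms: chloromethyl methyl ether, COCCl
Why: O-alkylation of both phenols gives acetal ethers that tolerate lithium–bromine exchange, palladium catalysis and fluoride.

Step 14
Reactants: 24 4-bromo-1,2-bis(methoxymethoxy)benzene; 22 6-{[(1S)-2,2-dimethyl-3-(4,4,5,5-tetramethyl-1,3,2-dioxaborolan-2-yl)cyclobut-3-en-1-yl]methyl}-7-methoxy-2,2-dimethyl-2H-chromen-5-yl trifluoromethanesulfonate
Product: 27 Cb-pinacolboryl bis(methoxymethyl) ether of the tetracyclic core (Cd S; Ca R; Cb S; boron on the concave face), via aryllithium 25 (not isolated), via lithium boronate complex 26 (not isolated)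
Conditions: 24, t-BuLi (2 equiv), Et2O, −78 °C; then 22, −78 °C → rt; solvent switch to THF (0.01 M); Pd(OAc)2 (5 mol%), 2,2′-bis[(dimethylamino)(phenyl)methyl]-1,1′-bis[bis(4-methoxy-3,5-dimethylphenyl)phosphino]ferrocene (6 mol%; Mandyphos diastereomer, of the handedness that matches the substrate), 60 °C
Reagents that add atoms: none
Why: Proposed new method: the aryllithium 25 adds to the boron of 22 to give the four-coordinate boronate 26, and zerovalent palladium, formed from Pd(OAc)2 and the bisphosphine, inserts into the aryl triflate to give a cationic arylpalladium that the one-carbon tether holds over the cyclobutene face bearing the CH2 group at Cd. Coordination of the alkene triggers a 1,2-shift of the catechol ring from boron to Cb on the face opposite palladium while the Ca–Pd bond forms, and reductive elimination from the six-membered palladacycle joins C5 of ring A to Ca. The closest known reaction type is the palladium-catalysed conjunctive cross-coupling of alkenylboron ate complexes with aryl triflates; new here are the intramolecular, ring-closing format and the cyclic, α,β-disubstituted alkenyl boronate. The cyclopentane closes in a 5-exo mode onto Ca, and only the cis ring fusion is within reach of the tether. Ca is set by the existing centre Cd through the tether (ring A and the CH2 group end up cis), and Cb is set by the antiperiplanar geometry of the metallate shift, which places the catechol ring trans to ring A and leaves boron on the concave face. The step needs the shift to win over direct transmetalation and over β-hydride elimination: a direct ring A–Cb coupling would require a bridgehead alkene in a bicyclo[3.1.1] frame, and the alkylpalladium at Ca has no syn β-hydrogen because the hydrogen on Cd is anti and Cb is fully substituted. High dilution disfavours intermolecular coupling, and a Heck-type insertion followed by displacement of palladium with inversion would converge on the same diastereomer.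

Step 15
Reactants: 27 Cb-pinacolboryl bis(methoxymethyl) ether of the tetracyclic core
Product: 28 bis(methoxymethyl) ether of the target (Cd S; Ca R; Cb S)
Conditions: Bu4NF·3H2O (3 equiv), toluene, 45 °C
Reagents that add atoms: none
Why: Fluoride adds to boron and the fluoroboronate is protonated at the benzylic carbon by the water of hydration on the boron-bearing face (SE2 with retention), so hydrogen takes the concave position that boron held; fluoride-promoted protodeboronation of a tertiary benzylic boronic ester, to which the acetal ethers, the chromene and the aryl methyl ether are inert.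

Step 16
Reactants: 28 bis(methoxymethyl) ether of the target
Product: 30 CNP0207533.1 (Cd S; Ca R; Cb S), via bis(trimethylsilyl) ether 29 (not isolated)
Conditions: Me3SiOTf, 2,2′-bipyridyl, MeCN, 0 °C → rt; then H2O, rt
Reagents that add atoms: none
Why: The silyl triflate–bipyridyl pair converts aryl methoxymethyl ethers into aryl silyl ethers under aprotic, buffered conditions that should leave the acid-sensitive chromene and the aryl methyl ether alone, and water then hydrolyses 29 to the catechol; no stereocentre is touched.

## Compound list

1 | N,N-dimethylisobutyramide | CC(C)C(=O)N(C)C | starting material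
2 | allyl acetate | C=CCOC(C)=O | starting material
3 | N,N-dimethyl-(2-methylprop-1-en-1-ylidene)ammonium triflate (keteniminium salt, formed in the flask) | CC(C)=C=[N+](C)C.[O-]S(=O)(=O)C(F)(F)F | intermediate
4 | N-[3-(acetoxymethyl)-2,2-dimethylcyclobutylidene]-N-methylmethanaminium triflate (racemic, formed in the flask) | CC(=O)OCC1CC(=[N+](C)C)C1(C)C.[O-]S(=O)(=O)C(F)(F)F | intermediate
5 | rac-(2,2-dimethyl-3-oxocyclobutyl)methyl acetate | CC(=O)OCC1CC(=O)C1(C)C | intermediate
6 | [(1S)-2,2-dimethyl-3-oxocyclobutyl]methyl acetate | CC(=O)OC[C@H]1CC(=O)C1(C)C | intermediate
7 | (3S)-3-(hydroxymethyl)-2,2-dimethylcyclobutan-1-one | OC[C@H]1CC(=O)C1(C)C | intermediate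
8 | (3S)-3-(iodomethyl)-2,2-dimethylcyclobutan-1-one | IC[C@H]1CC(=O)C1(C)C | intermediate
9 | 2′,6′-dihydroxy-4′-methoxyacetophenone | CC(=O)c1c(O)cc(OC)cc1O | starting material
10 | 5-hydroxy-7-methoxy-2,2-dimethylchroman-4-one | COc1cc2c(c(O)c1)C(=O)CC(C)(C)O2 | intermediate
11 | 7-methoxy-2,2-dimethylchromane-4,5-diol (racemic at C4, formed in the flask) | COc1cc2c(c(O)c1)C(O)CC(C)(C)O2 | intermediate
12 | 7-methoxy-2,2-dimethyl-2H-chromen-5-ol | COc1cc2c(c(O)c1)C=CC(C)(C)O2 | intermediate
13 | 7-methoxy-2,2-dimethyl-2H-chromen-5-yl N-isopropylcarbamate | COc1cc2c(c(OC(=O)NC(C)C)c1)C=CC(C)(C)O2 | intermediate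
14 | 7-methoxy-2,2-dimethyl-2H-chromen-5-yl N-isopropyl-N-(trimethylsilyl)carbamate (formed in the flask) | COc1cc2c(c(OC(=O)N(C(C)C)[Si](C)(C)C)c1)C=CC(C)(C)O2 | intermediate
15 | 6-lithio derivative of 14 (formed in the flask) | COc1cc2c(c(OC(=O)N(C(C)C)[Si](C)(C)C)c1[Li])C=CC(C)(C)O2 | intermediate
16 | 6-iodo derivative of 14 (formed in the flask) | COc1cc2c(c(OC(=O)N(C(C)C)[Si](C)(C)C)c1I)C=CC(C)(C)O2 | intermediate
17 | 6-iodo-7-methoxy-2,2-dimethyl-2H-chromen-5-yl N-isopropylcarbamate | COc1cc2c(c(OC(=O)NC(C)C)c1I)C=CC(C)(C)O2 | intermediate
18 | {[(1S)-2,2-dimethyl-3-oxocyclobutyl]methyl}zinc iodide (formed in the flask) | I[Zn]C[C@H]1CC(=O)C1(C)C | intermediate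
19 | 6-{[(1S)-2,2-dimethyl-3-oxocyclobutyl]methyl}-7-methoxy-2,2-dimethyl-2H-chromen-5-yl N-isopropylcarbamate | COc1cc2c(c(OC(=O)NC(C)C)c1C[C@H]1CC(=O)C1(C)C)C=CC(C)(C)O2 | intermediate
20 | (3S)-3-[(5-hydroxy-7-methoxy-2,2-dimethyl-2H-chromen-6-yl)methyl]-2,2-dimethylcyclobutan-1-one | COc1cc2c(c(O)c1C[C@H]1CC(=O)C1(C)C)C=CC(C)(C)O2 | intermediate
21 | 7-methoxy-2,2-dimethyl-6-{[(1S)-2,2-dimethyl-3-(trifluoromethanesulfonyloxy)cyclobut-3-en-1-yl]methyl}-2H-chromen-5-yl trifluoromethanesulfonate | COc1cc2c(c(OS(=O)(=O)C(F)(F)F)c1C[C@H]1C=C(OS(=O)(=O)C(F)(F)F)C1(C)C)C=CC(C)(C)O2 | intermediate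
22 | 6-{[(1S)-2,2-dimethyl-3-(4,4,5,5-tetramethyl-1,3,2-dioxaborolan-2-yl)cyclobut-3-en-1-yl]methyl}-7-methoxy-2,2-dimethyl-2H-chromen-5-yl trifluoromethanesulfonate (precursor of the key step) | COc1cc2c(c(OS(=O)(=O)C(F)(F)F)c1C[C@H]1C=C(B3OC(C)(C)C(C)(C)O3)C1(C)C)C=CC(C)(C)O2 | intermediate
23 | 4-bromobenzene-1,2-diol | Oc1ccc(Br)cc1O | starting material
24 | 4-bromo-1,2-bis(methoxymethoxy)benzene | COCOc1ccc(Br)cc1OCOC | intermediate
25 | [3,4-bis(methoxymethoxy)phenyl]lithium (formed in the flask) | [Li]c1ccc(OCOC)c(OCOC)c1 | intermediate
26 | lithium boronate complex from 22 and 25: boron bonded to the cyclobutenyl carbon Cb, the aryl group and pinacol (formed in the flask) | [Li+].COc1cc2c(c(OS(=O)(=O)C(F)(F)F)c1C[C@H]1C=C([B-]3(c4ccc(OCOC)c(OCOC)c4)OC(C)(C)C(C)(C)O3)C1(C)C)C=CC(C)(C)O2 | intermediate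
27 | tetracyclic core (7-methoxy-2,2-dimethyl-2H-chromene fused at C5–C6 to a cyclopentane, cis-fused at Cd–Ca to the gem-dimethylcyclobutane) with Cb bearing 3,4-bis(methoxymethoxy)phenyl on the convex face and pinacolboryl on the concave face; Cd S, Ca R, Cb S | COc1cc2c(c3c1C[C@H]1[C@@H]3[C@@](c3ccc(OCOC)c(OCOC)c3)(B3OC(C)(C)C(C)(C)O3)C1(C)C)C=CC(C)(C)O2 | intermediate
28 | bis(methoxymethyl) ether of the target; Cd S, Ca R, Cb S (Cb–H on the concave face, aryl groups trans) | COc1cc2c(c3c1C[C@H]1[C@@H]3[C@H](c3ccc(OCOC)c(OCOC)c3)C1(C)C)C=CC(C)(C)O2 | intermediate
29 | bis(trimethylsilyl) ether of the target (formed in the flask) | COc1cc2c(c3c1C[C@H]1[C@@H]3[C@H](c3ccc(O[Si](C)(C)C)c(O[Si](C)(C)C)c3)C1(C)C)C=CC(C)(C)O2 | intermediate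
30 | CNP0207533.1: tetracyclic core with 3,4-dihydroxyphenyl on Cb; Cd S, Ca R, Cb S | COc1cc2c(c3c1C[C@H]1[C@@H]3[C@H](c3ccc(O)c(O)c3)C1(C)C)C=CC(C)(C)O2 | target

## Step count and least certain steps

Total: 16 steps. Longest linear sequence: 11 steps (steps 5–12, 14, 15 and 16 from 9). The branch from 1 and 2 (steps 1–4, 9–12, 14–16) is equally long.

Step 14 (key step, new method). Four processes may interfere:
- Boronate complex formation may be incomplete at a boron flanked by the quaternary Cc, with the aryllithium attacking the sulfonyl group of the aryl triflate instead.
- Oxidative addition at the electron-rich, doubly ortho-substituted triflate may be so slow that the boronate complex is protonated first.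
- Intermolecular transmetalation (oligomers) may compete, because the shift must create a fully substituted carbon next to Cc.
- The chiral ligand may show a match/mismatch effect with the substrate; the matched enantiomer is to be established on the first runs.

Fallback with known chemistry, which sets out from 22 and comes back at 28, so that steps 14 and 15 are both bypassed: Suzuki–Miyaura coupling of the alkenyl boronate 22 with bromide 24 [Pd(PPh3)4, K3PO4 (aq), 1,4-dioxane, 70 °C; the hindered aryl triflate is expected to react more slowly than the aryl bromide] would give the 1-arylcyclobutene triflate F1. Intramolecular reductive Heck cyclisation of F1 [Pd(OAc)2, 1,3-bis(diphenylphosphino)propane, HCO2Na, DMF, 80 °C] would add ring A and palladium syn across Ca=Cb from the tether face (5-exo), and formate-derived hydride would replace palladium on Cb with retention. This gives the same trans-diaryl arrangement with hydrogen on the concave face.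

Step 15. Fluoride addition may be slow at a boron buried on the concave face between Cc and ring A, the electron-rich aryl group lowers the carbanion character that the protonolysis needs, and leakage through a free carbanion would allow protonation from the convex face (epimerisation at Cb). No external reagent can deliver hydrogen to the concave face, so the fallback avoids the C–B bond altogether. It sets out from 21, which also spares step 12, and comes back at 28: bromide 24 would be converted into the pinacol boronate F2 (n-BuLi, THF, −78 °C; then 2-isopropoxy-4,4,5,5-tetramethyl-1,3,2-dioxaborolane). F2 would be coupled chemoselectively at the alkenyl triflate of 21 [Pd(PPh3)4, K3PO4 (aq), THF, 40 °C] to give the aryl cyclobutene triflate F1, and the reductive Heck cyclisation described under step 14 would close the ring.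

Step 12. Oxidative addition may also occur at the aryl triflate, followed by aryl borylation or intermolecular coupling with the new alkenyl boronate. The fallback separates the two oxygens in time; it sets out from 20 and comes back at 22. Silylation of the phenol (t-BuMe2SiCl, imidazole, DMF) would give the silyl ether ketone F3. KN(SiMe3)2 and PhN(SO2CF3)2 would give the enol triflate F4. Borylation as in step 12, now without an aryl triflate, would give the alkenyl boronate F5. Bu4NF buffered with AcOH would free the phenol boronate F6, and PhN(SO2CF3)2 with Cs2CO3 in MeCN would give 22.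

Step 16. The electrophilic silicon reagent or adventitious acid may ionise the tertiary allylic aryl ether or hydrate the chromene, or cleavage of the second acetal next to a freed phenol may stall. The fallback changes the protecting-group strategy so that no electrophilic last step is needed; it sets out from 23 and 22 and comes back at 30. Silylation of 23 (t-BuMe2SiCl, imidazole, DMF) would give the bromide F7. Lithium–bromine exchange (t-BuLi) would give the aryllithium F8, which with 22 would form the boronate complex F9 and, under the conditions of step 14, the bis-silyl boronate F10. Excess Bu4NF·3H2O would then remove silicon and boron in one operation. In that case desilylation precedes protonolysis and the C–B cleavage has to run on a phenoxide, which is why this is the fallback and not the main line.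

Step 1. The allylic ester is a weakly nucleophilic alkene and its carbonyl oxygen may capture the keteniminium, so little cyclobutanone may form; the route also then depends on a resolution. The fallback uses the chiral pool, replaces steps 1–4 (and with them 1 and 2) and comes back at 8. It starts from commercial (1S,5S)-(−)-verbenone F11, whose C1 becomes Cd. Cleavage of the enone (RuCl3 cat., NaIO4) would give (1S,3R)-cis-pinononic acid F12. Baeyer–Villiger oxidation of the methyl ketone (mCPBA) would give the acetoxy acid F13 with retention. LiAlH4 would give the diol F14, selective Appel iodination of the primary alcohol would give the iodo alcohol F15, and oxidation with TEMPO and PhI(OAc)2 would give 8. The enantiomeric purity of the terpene would have to be checked and, if needed, raised by crystallisation of F12.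

## Further compounds

F1 | step 14 | 6-{[(1S)-3-[3,4-bis(methoxymethoxy)phenyl]-2,2-dimethylcyclobut-3-en-1-yl]methyl}-7-methoxy-2,2-dimethyl-2H-chromen-5-yl trifluoromethanesulfonate | COc1cc2c(c(OS(=O)(=O)C(F)(F)F)c1C[C@H]1C=C(c3ccc(OCOC)c(OCOC)c3)C1(C)C)C=CC(C)(C)O2
F2 | step 15 | 2-[3,4-bis(methoxymethoxy)phenyl]-4,4,5,5-tetramethyl-1,3,2-dioxaborolane | COCOc1ccc(B2OC(C)(C)C(C)(C)O2)cc1OCOC
F3 | step 12 | (3S)-3-{[5-(tert-butyldimethylsilyloxy)-7-methoxy-2,2-dimethyl-2H-chromen-6-yl]methyl}-2,2-dimethylcyclobutan-1-one | COc1cc2c(c(O[Si](C)(C)C(C)(C)C)c1C[C@H]1CC(=O)C1(C)C)C=CC(C)(C)O2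
F4 | step 12 | (3S)-3-{[5-(tert-butyldimethylsilyloxy)-7-methoxy-2,2-dimethyl-2H-chromen-6-yl]methyl}-4,4-dimethylcyclobut-1-en-1-yl trifluoromethanesulfonate | COc1cc2c(c(O[Si](C)(C)C(C)(C)C)c1C[C@H]1C=C(OS(=O)(=O)C(F)(F)F)C1(C)C)C=CC(C)(C)O2
F5 | step 12 | tert-butyl[(6-{[(1S)-2,2-dimethyl-3-(4,4,5,5-tetramethyl-1,3,2-dioxaborolan-2-yl)cyclobut-3-en-1-yl]methyl}-7-methoxy-2,2-dimethyl-2H-chromen-5-yl)oxy]dimethylsilane | COc1cc2c(c(O[Si](C)(C)C(C)(C)C)c1C[C@H]1C=C(B3OC(C)(C)C(C)(C)O3)C1(C)C)C=CC(C)(C)O2
F6 | step 12 | 6-{[(1S)-2,2-dimethyl-3-(4,4,5,5-tetramethyl-1,3,2-dioxaborolan-2-yl)cyclobut-3-en-1-yl]methyl}-7-methoxy-2,2-dimethyl-2H-chromen-5-ol | COc1cc2c(c(O)c1C[C@H]1C=C(B3OC(C)(C)C(C)(C)O3)C1(C)C)C=CC(C)(C)O2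
F7 | step 16 | 4-bromo-1,2-bis(tert-butyldimethylsilyloxy)benzene | CC(C)(C)[Si](C)(C)Oc1ccc(Br)cc1O[Si](C)(C)C(C)(C)C
F8 | step 16 | [3,4-bis(tert-butyldimethylsilyloxy)phenyl]lithium | [Li]c1ccc(O[Si](C)(C)C(C)(C)C)c(O[Si](C)(C)C(C)(C)C)c1
F9 | step 16 | lithium boronate complex from 22 and F8 | [Li+].COc1cc2c(c(OS(=O)(=O)C(F)(F)F)c1C[C@H]1C=C([B-]3(c4ccc(O[Si](C)(C)C(C)(C)C)c(O[Si](C)(C)C(C)(C)C)c4)OC(C)(C)C(C)(C)O3)C1(C)C)C=CC(C)(C)O2
F10 | step 16 | bis(tert-butyldimethylsilyl) analogue of 27 (Cd S, Ca R, Cb S; boron on the concave face) | COc1cc2c(c3c1C[C@H]1[C@@H]3[C@@](c3ccc(O[Si](C)(C)C(C)(C)C)c(O[Si](C)(C)C(C)(C)C)c3)(B3OC(C)(C)C(C)(C)O3)C1(C)C)C=CC(C)(C)O2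
F11 | step 1 | (1S,5S)-(−)-verbenone | CC1=CC(=O)[C@H]2C[C@@H]1C2(C)C
F12 | step 1 | (1S,3R)-3-acetyl-2,2-dimethylcyclobutane-1-carboxylic acid (cis-pinononic acid) | OC(=O)[C@H]1C[C@@H](C(C)=O)C1(C)C
F13 | step 1 | (1S,3R)-3-acetoxy-2,2-dimethylcyclobutane-1-carboxylic acid | OC(=O)[C@H]1C[C@@H](OC(C)=O)C1(C)C
F14 | step 1 | (1R,3S)-3-(hydroxymethyl)-2,2-dimethylcyclobutan-1-ol | OC[C@H]1C[C@@H](O)C1(C)C
F15 | step 1 | (1R,3S)-3-(iodomethyl)-2,2-dimethylcyclobutan-1-ol | IC[C@H]1C[C@@H](O)C1(C)C
A1 | alternative 1 | β-chlorovinyl methyl ketone: cyclobuta-fused cyclopentene with chlorine on the alkene carbon bonded to Ca, acetyl on the alkene carbon bonded to CH2, and 3,4-bis(methoxymethoxy)phenyl on Cb (configuration at Cd, Ca, Cb as in 30) | ClC3=C(C(C)=O)C[C@H]1[C@@H]3[C@H](c3ccc(OCOC)c(OCOC)c3)C1(C)C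
A2 | alternative 1 | methyl 2,4-dihydroxybenzoate fused to the cyclobuta-indane core, bis(methoxymethyl) ether at the catechol | Oc1cc(O)c(C(=O)OC)c3c1C[C@H]1[C@@H]3[C@H](c3ccc(OCOC)c(OCOC)c3)C1(C)C
A3 | alternative 2 | NH-pyrrolidine with nitrogen bridging Ca and Cb, fused to the indane of the chromanone, catechol as bis(tert-butyldimethylsilyl) ether | COc1cc2c(c3c1C[C@H]1[C@@H]3N[C@H](c3ccc(O[Si](C)(C)C(C)(C)C)c(O[Si](C)(C)C(C)(C)C)c3)C1(C)C)C(=O)CC(C)(C)O2
A4 | alternative 2 | bis(tert-butyldimethylsilyl) chromanone form of the target | COc1cc2c(c3c1C[C@H]1[C@@H]3[C@H](c3ccc(O[Si](C)(C)C(C)(C)C)c(O[Si](C)(C)C(C)(C)C)c3)C1(C)C)C(=O)CC(C)(C)O2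
A5 | alternative 3 | diquinane α-diazoketone: cyclopentanone ring Cd–Ca–Cb–C(=O)–C(=N2) fused to the chromene-indane, catechol as bis(methoxymethyl) ether | COc1cc2c(c3c1C[C@H]1[C@@H]3[C@H](c3ccc(OCOC)c(OCOC)c3)C(=O)C1=[N+]=[N-])C=CC(C)(C)O2
A6 | alternative 3 | cyclobutane methyl ester with the ester carbon on Cc, catechol as bis(methoxymethyl) ether | COc1cc2c(c3c1C[C@H]1[C@@H]3[C@H](c3ccc(OCOC)c(OCOC)c3)[C@H]1C(=O)OC)C=CC(C)(C)O2
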